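(The runs are simulated for an exercise; scatter was added.)

The ratio of product made to charge still unturned, the odds, is what we follow here. For a rate proportional to c(starting material) times c(product), which is autocatalysis, the logarithm of the odds climbs in a straight line with time.

| setting | blue | grey | ochre |
|---|---|---|---|
| starting material | 1.00 M | 1.50 M | 2.10 M |
| time |  |  | 33 min |

- blue run (time / min: [product] / M): 6.6: 0.054; 13: 0.157; 20: 0.269; 26: 0.419; 33: 0.600
- grey run (time / min: [product] / M): 6.6: 0.086; 13: 0.252; 20: 0.546; 26: 0.869; 33: 1.137

(scatter of a reading: 0.01 M)

- apparent order in [starting material] of the starting rate, round the charge of the blue run (the rate where two percent of its starting material have turned into product) (one fixed amount of product, the same in the runs compared)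
- product in the ochre run at 33 min, as a share of the starting material charged

- Overall: starting material -> product.
- Constant volume, constant temperature.
- Readings of a species count what is bound in complexes too.
- An order is taken over about fifteen percent of the charge, up and down.

Both runs start slowly and then climb, so we take the log odds from the third reading to the fifth. The blue run reads a slope of 0.108 min⁻¹, the grey run 0.131 min⁻¹. The plain law makes this slope proportional to the charge. Yet the charge rose 1.50-fold and the slope 1.21-fold.

So we carry the charge exponent, the power of the charge that the odds slope follows, which reads 0.469. The grey odds reach 1 at 24.3 min. We assume that this crossing time shrinks by the same power. For the ochre run, the slope becomes 0.153 min⁻¹ and the crossing time 20.7 min. That gives us 86.8% of the charge as product at 33 min.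

The forecast gives an order of 1 and a share of 81%, on the ground that “rate rises as product builds”. Our share stands above the forecast's.

The flask gives an order of 0.85 and a share of 86.1%.

    2 starting material ⇌ substrate dimer, settled at all times (0.1670 M⁻¹)
    starting material → product (0.007500 min⁻¹)
    2 starting material → homo dimer (0.003276 M⁻¹ min⁻¹)
    starting material + product → 2 product (0.1218 M⁻¹ min⁻¹)

Without the step starting material + product → 2 product, the simulated ochre run gives 14.6%, so that step carries the ochre share. Carried from the grey run back to the blue run, the exponent 0.469 puts the crossing at 29.4 min, and in the flask the blue run comes to half of its charge at 29.1 min.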